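## Retrosynthetic overview

- The strategy rests on ring A C4, the only stereocentre: a quaternary carbon bearing methyl and prenyl inside a 2-acyl-3,5-dihydroxycyclohexa-2,5-dien-1-one. This ring is the C-prenylated, dearomatized form of a flat, fully substituted acylphloroglucinol.
- Last disconnection: the C4–CH2(prenyl) bond, made by enantioselective palladium-catalysed dearomative prenylation of the aromatic methylene-bridged dimer with tert-butyl prenyl carbonate.
- The dimer is cut at the ArCH2–Ar bond: an ortho-quinone methide from the Mannich base of the ring A monomer is trapped by the ring B monomer.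
- The monomers come from Friedel–Crafts hexanoylation of 2-methylphloroglucinol and of phloroglucinol, the latter followed by O-methylation para to the ketone.
- No ring is formed anywhere: both carbocycles are bought as phloroglucinols, and ring A is dearomatized in the last step.

Key step: step 7

Assumption: the sense of face selection by the ligand on this anion cannot be predicted with confidence, so the (R,R) ligand is written and its (S,S) mirror image is used instead if the first run is enriched in the (R)-product; the descriptor (S) refers to the enol tautomer drawn for 12.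

## Route

Step 1
Reactants: 1 2-methylbenzene-1,3,5-triol; 2 hexanoyl chloride
Product: 3 1-(2,4,6-trihydroxy-3-methylphenyl)hexan-1-one
Conditions: AlCl3 (4 equiv), PhNO2–CH2Cl2, 0 °C to 60 °C; then ice/1 M HCl
Reagents that add atoms: none
Why: Friedel–Crafts C-acylation; the two free ring carbons of 1 are equivalent and the first acyl group deactivates the ring, so the mono-ketone should form, and no stereocentre is involved.

Step 2
Reactants: 4 benzene-1,3,5-triol; 2 hexanoyl chloride
Product: 5 1-(2,4,6-trihydroxyphenyl)hexan-1-one
Conditions: AlCl3 (4 equiv), PhNO2–CH2Cl2, 0 °C to 60 °C; then ice/1 M HCl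
Reagents that add atoms: none
Why: Friedel–Crafts C-acylation of phloroglucinol with one equivalent of acid chloride, which should stop at the mono-ketone because the acyl group deactivates the ring.

Step 3
Reactants: 5 1-(2,4,6-trihydroxyphenyl)hexan-1-one
Product: 6 1-(2,6-dihydroxy-4-methoxyphenyl)hexan-1-one
Conditions: Me2SO4 (1.0 equiv), K2CO3 (1.0 equiv), acetone, reflux
Reagents that add atoms: dimethyl sulfate, COS(=O)(=O)OC
Why: Williamson-type O-methylation with one equivalent each of base and electrophile; the hydroxyl para to the ketone is the most acidic, while the two ortho hydroxyls share the hydrogen-bond chelate with the carbonyl group and are less nucleophilic, so the 4-methyl ether should predominate.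

Step 4
Reactants: 3 1-(2,4,6-trihydroxy-3-methylphenyl)hexan-1-one
Product: 7 1-{3-[(dimethylamino)methyl]-2,4,6-trihydroxy-5-methylphenyl}hexan-1-one
Conditions: N,N-dimethylmethylideneammonium iodide (1.05 equiv), Et3N (1.0 equiv), CH2Cl2, 0 °C to rt
Reagents that add atoms: N,N-dimethylmethylideneammonium iodide, C=[N+](C)C.[I-]
Why: Mannich aminomethylation with a preformed iminium salt; 3 has a single unsubstituted ring carbon, so one aminomethyl group enters there, and the iminium ion, unlike free formaldehyde, should not bridge two molecules of 3.

Step 5
Reactants: 7 1-{3-[(dimethylamino)methyl]-2,4,6-trihydroxy-5-methylphenyl}hexan-1-one; 6 1-(2,6-dihydroxy-4-methoxyphenyl)hexan-1-one (3 equiv, excess recovered)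
Product: 9 1-{3-[(3-hexanoyl-2,4-dihydroxy-6-methoxyphenyl)methyl]-2,4,6-trihydroxy-5-methylphenyl}hexan-1-one, via ortho-quinone methide 8 (not isolated)
Conditions: 1,4-dioxane, 100 °C, slow N2 purge
Reagents that add atoms: none
Why: Thermal loss of dimethylamine from the ortho-hydroxybenzylamine gives ortho-quinone methide 8, which is trapped by Friedel–Crafts-type conjugate addition of one of the two equivalent free ring carbons of 6 (kept in excess to hold back a second alkylation), and tautomerization restores both aromatic rings.

Step 6
Reactants: 10 3-methylbut-2-en-1-ol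
Product: 11 tert-butyl 3-methylbut-2-en-1-yl carbonate
Conditions: Boc2O (1.2 equiv), Bu4NHSO4 (cat.), 30% aq NaOH, CH2Cl2, 0 °C to rt
Reagents that add atoms: di-tert-butyl dicarbonate, CC(C)(C)OC(=O)OC(=O)OC(C)(C)C
Why: Phase-transfer O-acylation of the primary allylic alcohol with Boc anhydride, a standard preparation of allylic tert-butyl carbonates.

Step 7
Reactants: 9 1-{3-[(3-hexanoyl-2,4-dihydroxy-6-methoxyphenyl)methyl]-2,4,6-trihydroxy-5-methylphenyl}hexan-1-one; 11 tert-butyl 3-methylbut-2-en-1-yl carbonate (1.05 equiv)
Product: 12 (4S)-2-hexanoyl-6-[(3-hexanoyl-2,4-dihydroxy-6-methoxyphenyl)methyl]-3,5-dihydroxy-4-methyl-4-(3-methylbut-2-en-1-yl)cyclohexa-2,5-dien-1-one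
Conditions: Pd2(dba)3·CHCl3 (2.5 mol%), N,N′-[(1R,2R)-cyclohexane-1,2-diyl]bis[2-(diphenylphosphanyl)benzamide] (7.5 mol%), degassed 1,4-dioxane, 0 °C to rt; then aq citric acid
Reagents that add atoms: none
Why: Proposed new method: zerovalent palladium bound to the bisphosphine opens 11 by oxidative ionization, and loss of carbon dioxide leaves a cationic π-prenyl complex of divalent palladium with tert-butoxide; the base takes the most acidic proton of 9, the ring A hydroxyl para to the hexanoyl group, and the vinylogous carboxylate so formed attacks the unsubstituted allyl terminus through its methyl-bearing ring carbon in an outer-sphere step, and because the new centre carries no hydrogen, tautomerization back to a phenol is closed off. The closest known reactions are the racemic palladium-catalysed dearomative Tsuji–Trost prenylation of acylphloroglucinols and the enantioselective palladium-catalysed allylic dearomatization of substituted 2-naphthols with this ligand family; new here is ligand-controlled face selection on an acylphloroglucinol anion. No ring is closed. The (S) centre is set by catalyst control alone: the chiral pocket around the π-prenyl unit has to tell apart the two enantiotopic faces of the flat anion, helped by the unlike flanks of the reacting carbon (a chelated hydroxy ketone on one side, the oxido carbon and the bulky arylmethyl group on the other). The step needs site selectivity for the methyl-bearing over the arylmethyl-bearing carbon (the smaller methyl group), C- over O-prenylation (O-prenyl ethers of so acidic a phenol re-ionize on palladium and drain to the C-alkylated product), linear over reverse prenylation (the crowded nucleophilic carbon goes to the CH2 terminus) and ring A over ring B (ring B has only the two less acidic hydroxyls ortho to its ketone, only one of them chelated at a time, and no base is present beyond the one equivalent released from 11). Over-prenylation is limited by the near-stoichiometric amount of 11 and by the bulky arylmethyl group on the only ring carbon of 12 that is still nucleophilic.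

The enantiomeric purity of 12 is to be assayed by HPLC on a chiral stationary phase, and the configuration assigned by electronic circular dichroism or by X-ray analysis of a crystalline salt.

## Compound list

1 | 2-methylbenzene-1,3,5-triol | Cc1c(O)cc(O)cc1O | starting material
2 | hexanoyl chloride | CCCCCC(Cl)=O | starting material
3 | 1-(2,4,6-trihydroxy-3-methylphenyl)hexan-1-one | CCCCCC(=O)c1c(O)c(C)c(O)cc1O | intermediate
4 | benzene-1,3,5-triol (phloroglucinol) | Oc1cc(O)cc(O)c1 | starting material
5 | 1-(2,4,6-trihydroxyphenyl)hexan-1-one | CCCCCC(=O)c1c(O)cc(O)cc1O | intermediate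
6 | 1-(2,6-dihydroxy-4-methoxyphenyl)hexan-1-one | CCCCCC(=O)c1c(O)cc(OC)cc1O | intermediate
7 | 1-{3-[(dimethylamino)methyl]-2,4,6-trihydroxy-5-methylphenyl}hexan-1-one | CCCCCC(=O)c1c(O)c(C)c(O)c(CN(C)C)c1O | intermediate
8 | 2-hexanoyl-3,5-dihydroxy-4-methyl-6-methylidenecyclohexa-2,4-dien-1-one (ortho-quinone methide) | CCCCCC(=O)C1=C(O)C(C)=C(O)C(=C)C1=O | intermediate (not isolated)
9 | 1-{3-[(3-hexanoyl-2,4-dihydroxy-6-methoxyphenyl)methyl]-2,4,6-trihydroxy-5-methylphenyl}hexan-1-one (aromatic methylene-bridged dimer) | CCCCCC(=O)c1c(O)c(C)c(O)c(Cc2c(OC)cc(O)c(C(=O)CCCCC)c2O)c1O | intermediate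
10 | 3-methylbut-2-en-1-ol | CC(C)=CCO | starting material
11 | tert-butyl 3-methylbut-2-en-1-yl carbonate | CC(C)=CCOC(=O)OC(C)(C)C | intermediate
12 | (4S)-2-hexanoyl-6-[(3-hexanoyl-2,4-dihydroxy-6-methoxyphenyl)methyl]-3,5-dihydroxy-4-methyl-4-(3-methylbut-2-en-1-yl)cyclohexa-2,5-dien-1-one (CNP0108719.1) | CCCCCC(=O)C1=C(O)[C@@](C)(CC=C(C)C)C(O)=C(Cc2c(OC)cc(O)c(C(=O)CCCCC)c2O)C1=O | target

## Step count and risks

Total step count: 7.
Longest linear sequence: 4 steps (1 → 3 → 7 → 9 → 12, or 4 → 5 → 6 → 9 → 12).

Steps most likely to fail:

1. Step 7 (carries the label). What may go wrong: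
 - poor face selection by the ligand;
 - competing attack through the arylmethyl-bearing ring carbon or through oxygen;
 - reverse prenylation;
 - stalling of turnover as the more acidic product sequesters the base released in each cycle.

 Fallback, from 9 back to 12: the same bond is made without asymmetric induction, using 11 with Pd(PPh3)4 in THF at room temperature, the known racemic dearomative Tsuji–Trost prenylation of acylphloroglucinols. This should give rac-2-hexanoyl-6-[(3-hexanoyl-2,4-dihydroxy-6-methoxyphenyl)methyl]-3,5-dihydroxy-4-methyl-4-(3-methylbut-2-en-1-yl)cyclohexa-2,5-dien-1-one F1. The enantiomers are then separated by preparative HPLC on an amylose tris(3,5-dimethylphenylcarbamate) stationary phase; crystallisation of diastereomeric salts of this strongly acidic enolized triketone with (1R,2R)-cyclohexane-1,2-diamine is a second option. The (S)-enantiomer is 12, where the route is rejoined, and the (4R)-2-hexanoyl-6-[(3-hexanoyl-2,4-dihydroxy-6-methoxyphenyl)methyl]-3,5-dihydroxy-4-methyl-4-(3-methylbut-2-en-1-yl)cyclohexa-2,5-dien-1-one F2 is set aside.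

2. Step 5. What may go wrong:
 - a second alkylation at the remaining free ring carbon of ring B, leading to 2:1 adducts;
 - exchange of the aryl groups across the methylene bridge, promoted by heat and the liberated amine, so that symmetrical dimers build up;
 - sluggish elimination from the zwitterionic Mannich base.

 Fallback, from 3 and 6 back to 9: the preformed Mannich base is given up. Compounds 3 and 6 (the latter in excess) are condensed directly with 37% aqueous formaldehyde in 1% aqueous NaOH at 0 °C to room temperature for a short time, then acidified with HCl. This is the classical one-pot way to mixed methylene-bis-acylphloroglucinols. Compound 9 is separated by chromatography from the two symmetrical dimers, which differ from it in the number of free hydroxyls. No compound outside the compound list is made on this way (F0).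

3. Step 3. What may go wrong: over-methylation to the dimethyl ether, or methylation of an ortho hydroxyl, giving mixtures that are hard to separate.

 Fallback, from 2 back to 6: the methyl ether is brought in before the ketone. Friedel–Crafts acylation of commercial 1,3,5-trimethoxybenzene F3 with 2 (AlCl3, CH2Cl2, 0 °C) should give 1-(2,4,6-trimethoxyphenyl)hexan-1-one F4 as the only possible isomer. Chelation-assisted cleavage of the two methyl ethers ortho to the ketone with excess AlCl3 (CH2Cl2 or chlorobenzene, rt to 60 °C) should leave the para methoxyl untouched and return to the route at 6.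

Further compounds
F1 | step 7 | rac-2-hexanoyl-6-[(3-hexanoyl-2,4-dihydroxy-6-methoxyphenyl)methyl]-3,5-dihydroxy-4-methyl-4-(3-methylbut-2-en-1-yl)cyclohexa-2,5-dien-1-one (racemate) | CCCCCC(=O)C1=C(O)C(C)(CC=C(C)C)C(O)=C(Cc2c(OC)cc(O)c(C(=O)CCCCC)c2O)C1=O
F2 | step 7 | (4R)-2-hexanoyl-6-[(3-hexanoyl-2,4-dihydroxy-6-methoxyphenyl)methyl]-3,5-dihydroxy-4-methyl-4-(3-methylbut-2-en-1-yl)cyclohexa-2,5-dien-1-one | CCCCCC(=O)C1=C(O)[C@](C)(CC=C(C)C)C(O)=C(Cc2c(OC)cc(O)c(C(=O)CCCCC)c2O)C1=O
F0 | step 5 | none | none
F3 | step 3 | 1,3,5-trimethoxybenzene (commercial) | COc1cc(OC)cc(OC)c1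
F4 | step 3 | 1-(2,4,6-trimethoxyphenyl)hexan-1-one | CCCCCC(=O)c1c(OC)cc(OC)cc1OC
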